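**Compound numbers used throughout:** 1 meso diacetate, 2 nitromethane, 3 nitro acetate, 5 methyl carbamate, 7 N-Boc-N-methyl allylic alcohol, 8 enone, 9 methylated enone, 10 allylic alcohol, 12 silyl ether amine, 13 2,3-dibromopropene, 14 cyclisation precursor, 15 cyclisation product, 16 saturated silyl ether, 17 C6-epimeric amino alcohol, 18 ferulic acid, 19 its tosylate, 20 cyclobutane diacid, 21 bis-tosyl diester, 22 target. Compounds 4, 6 and 11 are not isolated.

## The problem

Target 22 is a twofold ester. A head-to-tail cyclobutane-1,3-dicarboxylic acid with 4-hydroxy-3-methoxyphenyl groups at C2 and C4 (aryls trans to each other, carboxyls trans to each other, centrosymmetric core) acylates the C6 oxygen of two identical amino alcohols. Each alcohol is a cis-fused octahydrocyclopenta[c]pyridine (C1, N2, C3, C4, C4a, C5, C6, C7, C7a) with an N-methyl group and five contiguous stereocentres (4R,4aS,6R,7S,7aR). H4, H4a and H7a lie on one face, and the C7 methyl and the C6 oxygen lie on the convex face of the five-membered ring. Because the core is achiral, all absolute configuration resides in the alkaloid halves, so one diacid can be joined to two equivalents of one enantiopure alcohol. Inside the alkaloid a single centre can relay to the rest: C7a directs C7 (alkylation trans to it), C7a and C7 direct the C6 carbinol, the C7a–C1 tether forces the cis fusion at C4a, and the folded bicycle directs the C4 methyl. The fragile parts are the two hindered esters on epimerisable cyclobutane methines (no strong base or hydride after esterification), the free phenols (competing nucleophiles in any esterification) and the two basic amines. The enabling feature is that C4 carries a methyl that can be an exocyclic methylene, i.e. the internal carbon of a 2-haloallyl group on N2, and that the C4–C4a bond ends at a ring-fusion methine whose neighbour C5 is a plain methylene. C4a=C5 can therefore be the alkene of a cyclopentene, and a C6 oxygen placed on the face of the incoming metal leaves a C5–palladium bond without a syn β-hydrogen.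

## Retrosynthesis

**22 ⇒ 21 ⇒ 20 + two 17.** The phenols are masked as tosylates (21), and both C6–O ester bonds are cut with inversion, giving diacid 20 and the 6S alcohol 17. The neighbouring cut, acyl–oxygen with retention, would need the 6R alcohol. Its silyl ether would present H6 syn to palladium in the ring closure further back, so the inversion is demanded by the key step and is no detour. The precursor is half the size and the diacid is achiral. The forward reaction must achieve SN2 displacement at a hindered secondary carbinol twice without activating the acid as an acyl donor, so the cyclobutane methines are never made enolisable.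

**20 ⇒ 19 ⇒ 18.** The cyclobutane bonds C1–C2 and C3–C4 are cut, a [2+2] retron, giving two molecules of cinnamic acid 19, the tosylate of 18. Dimerisation in solution would give regio- and stereoisomer mixtures; a crystal lattice with antiparallel neighbours fixes head-to-tail union and the relative configuration of all four centres at once. The tosyl group is both the phenol protection for the esterification and the substituent that shapes the lattice. The forward reaction needs a photoactive crystal form of 19.

**17 ⇒ 16 ⇒ 15.** The O–Si bond and the two new C–H bonds of the C4 methyl are cut, leading back to the 4-methylene silyl ether 15. Against setting C4 on an open chain, this postpones the centre until the bicycle exists and its convex face can deliver hydrogen. The forward hydrogenation must add from the face of H4a without moving the double bond into the ring.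

**15 ⇒ 14.** The C4–C4a bond is cut, opening the piperidine to the N-(2-bromoallyl)amine 14 on a cyclopentene. The neighbouring cuts N2–C3 or N2–C1 would require C4a (and C4) to be set beforehand on a flexible arm, whereas this cut creates C4a under tether control. The precursor is monocyclic with three stereocentres. The forward step must close 6-exo, give the cis fusion, and end with hydride on C5.

**14 ⇒ 12 + 13.** The N2–C3 bond is cut to the secondary amine 12 and dibromide 13. This is the only place the three-carbon unit can enter after all base-mediated chemistry is finished. The forward step is a simple allylic N-alkylation that leaves the vinyl bromide intact.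

**12 ⇒ 10 ⇒ 9.** The silyl ether and the N–H are traced to carbamate alcohol 10 (one operation covers both), and the C6–H bond to enone 9. Reducing the ketone last among the ring centres lets C7a and C7 decide C6. The forward reduction must be 1,2-selective and place the oxygen cis to the aminomethyl arm and trans to the methyl.

**9 ⇒ 8 ⇒ 7.** The C7–CH3 bond is cut to enone 8, and the enone is traced to allylic alcohol 7. C7 lies between two sp3 centres and can only be activated as the α′ position of a ketone at C6. The forward methylation must be kinetic and trans to the neighbouring arm.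

**7 ⇒ 5 ⇒ 3 ⇒ 1 + 2.** The N-methyl carbon is traced to the carbamate carbon of 5, the nitrogen to the nitro group of 3, and the C7a–C1 bond is cut to meso diacetate 1 and nitromethane 2. Desymmetrising 1 gives C7a, the centre from which all others follow, in one catalytic step from two commodity compounds. The acetoxy centre of 3 is later oxidised and serves only to place the oxygen 1,4 to the new carbon. The forward reaction must select one enantiotopic acetate and stop after one substitution.

## Roads not taken

**Alternative 1:** This road cuts the two cyclobutane–aryl bonds of the core. The trans bis(8-quinolyl)amide of cyclobutane-1,3-dicarboxylic acid A2 would be arylated twice with 1-(benzyloxy)-4-iodo-2-methoxybenzene A3 under Pd(OAc)2 catalysis, once at each ring methylene and each time cis to a different amide, giving the O,O'-dibenzyl bis(8-quinolyl)amide A1. It is a solution reaction that does not depend on crystal packing and could take two different aryl groups, and in that respect it is better than the lattice-controlled dimerisation of 19. For this target its weak points are: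
- over-arylation, since each amide can direct to both methylenes;
- removal of two aminoquinoline amides from an epimerisable cyclobutane;
- several more steps for a fragment that the chosen plan makes in two, without reagents.

It also leaves the real difficulty, the five stereocentres of each alkaloid half, untouched. The chosen plan answers it with step economy on the core and a defined fallback if the crystal of 19 is not photoactive.

**Alternative 2:** This road cuts C4a–C7a and C6–C7 of the five-membered ring. Cyclopenta-1,3-diene A5 and 3-[(E)-but-2-enoyl]oxazolidin-2-one A6 would combine in an endo-selective Diels–Alder reaction under the Cu(SbF6)2 complex of a tert-butyl bis(oxazoline) to give norbornene imide A4. Later oxidation of the alkene to a ketone and Baeyer–Villiger cleavage would release the cyclopentane with the C6 oxygen. In stereocentre economy this is better than the chosen plan: one catalytic step sets C4a, C6, C7 and C7a. The price comes afterwards: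
- the two alkene carbons of A4 are nearly equivalent, so placing the ketone for the Baeyer–Villiger step is a regiochemical problem;
- the C4 methyl has to be introduced by enolate alkylation of the resulting lactone, with uncertain facial control;
- the piperidine must then be assembled through an imide and reduced.

The chosen plan sets against it unambiguous regiochemistry at every stage and a C4 centre set on the finished bicycle.

**Alternative 3:** This road cuts C4a–C5 and, transiently, C4–C5. Diazoketone A8 would give, with Rh2(OAc)4, a carbenoid at C5 that adds to the C4=C4a alkene of the tetrahydropyridine, closing the cyclopentanone and a cyclopropane in the tricyclic ketone A7. Reductive cleavage of C4–C5 would then expose the C4 methyl. Its merits are two ring bonds in one step and a C6 ketone from which either carbinol epimer could be reached, which the chosen plan (with its fixed C6 epimer and final inversion) does not offer. Its weak points are: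
- A8 already carries C7 and C7a, for which no short asymmetric entry is evident;
- the cyclopropane can open at C4–C5 or at C4a–C5;
- C4 is set by protonation of an open-shell or anionic centre with no obvious bias.

The chosen plan derives all centres from one catalytic desymmetrisation and sets C4 by a surface reaction on a rigid bicycle.

Key step: step 9

## Route

Assumption: in step 1 the (R,R) enantiomer of the bis(phosphino)benzamide ligand is taken to ionise the acetate on the (S)-configured carbon of 1; should the sense be the opposite, the (S,S) ligand is used and nothing else changes.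

Step 1
Reactants: 1 cis-cyclopent-4-ene-1,3-diyl diacetate; 2 nitromethane
Product: 3 (1R,4S)-4-(nitromethyl)cyclopent-2-en-1-yl acetate
Conditions: Pd2(dba)3·CHCl3 (cat.), (1R,2R)-N,N'-bis[2-(diphenylphosphino)benzoyl]cyclohexane-1,2-diamine (cat.), CH3NO2 (5 equiv), Cs2CO3, THF, 0 °C to rt
Reagents that add atoms: none
Why: Tsuji–Trost asymmetric allylic alkylation of a meso diester; the chiral catalyst ionises one enantiotopic acetate anti to palladium and the nitronate attacks the allyl terminus remote from the remaining acetate, again anti to palladium, so the net retention gives the cis 1,4 product and sets C7a, while the second acetate sits at the mismatched position and excess nitromethane suppresses double alkylation.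

Step 2
Reactants: 3 (1R,4S)-4-(nitromethyl)cyclopent-2-en-1-yl acetate
Product: 5 (1R,4S)-4-{[(methoxycarbonyl)amino]methyl}cyclopent-2-en-1-yl acetate, via amino acetate 4 (not isolated)
Conditions: Zn dust, 2 M HCl, EtOH, 0 °C to rt; filter; then ClCO2Me, NaHCO3, THF/H2O, 0 °C
Reagents that add atoms: methyl chloroformate COC(=O)Cl
Why: Dissolving-metal reduction of a primary nitroalkane leaves the alkene and the allylic acetate alone; the amine stays protonated until it is acylated, which prevents O-to-N acetyl transfer, and Schotten–Baumann carbamoylation then gives the carbamate whose carbonyl carbon will become the N-methyl group.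

Step 3
Reactants: 5 (1R,4S)-4-{[(methoxycarbonyl)amino]methyl}cyclopent-2-en-1-yl acetate
Product: 7 tert-butyl {[(1S,4R)-4-hydroxycyclopent-2-en-1-yl]methyl}(methyl)carbamate, via N-methylamino alcohol 6 (not isolated)
Conditions: LiAlH4, THF, reflux; Fieser work-up, filter; then Boc2O, THF, rt
Reagents that add atoms: di-tert-butyl dicarbonate CC(C)(C)OC(=O)OC(=O)OC(C)(C)C
Why: LiAlH4 reduces an N-H carbamate to the N-methylamine and cleaves the acetate in the same operation (hydride reduction of carbamate and ester); the secondary amine is far more nucleophilic than the allylic alcohol, so Boc2O without an acylation catalyst protects nitrogen only.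

Step 4
Reactants: 7 tert-butyl {[(1S,4R)-4-hydroxycyclopent-2-en-1-yl]methyl}(methyl)carbamate
Product: 8 tert-butyl methyl{[(1S)-4-oxocyclopent-2-en-1-yl]methyl}carbamate
Conditions: activated MnO2 (excess), CH2Cl2, rt
Reagents that add atoms: none
Why: Allylic alcohol oxidation on MnO2 under neutral conditions, so the γ-stereocentre (C7a) is not exposed to base and cannot epimerise through a dienol.

Step 5
Reactants: 8 tert-butyl methyl{[(1S)-4-oxocyclopent-2-en-1-yl]methyl}carbamate
Product: 9 tert-butyl methyl{[(1R,5S)-5-methyl-4-oxocyclopent-2-en-1-yl]methyl}carbamate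
Conditions: LDA (1.1 equiv), THF, −78 °C; MeI, −78 to −40 °C
Reagents that add atoms: iodomethane CI
Why: Kinetic α′-deprotonation of a cyclopentenone gives the cross-conjugated enolate, which is methylated anti to the adjacent carbamoylmethyl arm (enolate alkylation under 1,2-induction), setting C7 trans to C7a; the trans isomer is also the more stable one, and the fully substituted carbamate has no acidic N–H.

Step 6
Reactants: 9 tert-butyl methyl{[(1R,5S)-5-methyl-4-oxocyclopent-2-en-1-yl]methyl}carbamate
Product: 10 tert-butyl {[(1R,4S,5S)-4-hydroxy-5-methylcyclopent-2-en-1-yl]methyl}(methyl)carbamate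
Conditions: NaBH4, CeCl3·7H2O, MeOH, −78 °C
Reagents that add atoms: none
Why: Luche 1,2-reduction; hydride should enter anti to the larger arm at the 4-position of the enone, as 4-substituted cyclopentenones normally give the cis 1,4 alcohol, and a small hydride also favours the trans 2-methylcyclopentanol arrangement, so both effects point to the alcohol cis to the arm and trans to the methyl (6S in the later numbering).

Step 7
Reactants: 10 tert-butyl {[(1R,4S,5S)-4-hydroxy-5-methylcyclopent-2-en-1-yl]methyl}(methyl)carbamate
Product: 12 1-[(1R,4S,5S)-4-{[tert-butyl(dimethyl)silyl]oxy}-5-methylcyclopent-2-en-1-yl]-N-methylmethanamine, via silyl carbamate silyl ether 11 (not isolated)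
Conditions: TBSOTf (2.5 equiv), 2,6-lutidine, CH2Cl2, 0 °C to rt; then K2CO3, MeOH/H2O, rt
Reagents that add atoms: tert-butyldimethylsilyl trifluoromethanesulfonate CC(C)(C)[Si](C)(C)OS(=O)(=O)C(F)(F)F
Why: The silyl triflate silylates the alcohol and converts the tert-butyl carbamate into the silyl carbamate with loss of isobutene (silyl triflate cleavage of Boc groups); mild aqueous methanolysis then hydrolyses only the silyl carbamate, which decarboxylates to the secondary amine while the silyl ether stays.

Step 8
Reactants: 12 1-[(1R,4S,5S)-4-{[tert-butyl(dimethyl)silyl]oxy}-5-methylcyclopent-2-en-1-yl]-N-methylmethanamine; 13 2,3-dibromoprop-1-ene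
Product: 14 N-(2-bromoprop-2-en-1-yl)-1-[(1R,4S,5S)-4-{[tert-butyl(dimethyl)silyl]oxy}-5-methylcyclopent-2-en-1-yl]-N-methylmethanamine
Conditions: K2CO3, MeCN, 0 °C to rt (1.05 equiv of 13)
Reagents that add atoms: none
Why: SN2 N-alkylation at the allylic bromide; the vinylic bromide does not react, and near-stoichiometric dibromide limits quaternisation.

Step 9
Reactants: 14 N-(2-bromoprop-2-en-1-yl)-1-[(1R,4S,5S)-4-{[tert-butyl(dimethyl)silyl]oxy}-5-methylcyclopent-2-en-1-yl]-N-methylmethanamine
Product: 15 (4aR,6S,7S,7aR)-6-{[tert-butyl(dimethyl)silyl]oxy}-2,7-dimethyl-4-methylideneoctahydro-1H-cyclopenta[c]pyridine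
Conditions: Pd(OAc)2 (10 mol %), PPh3 (20 mol %), HCO2Na (1.5 equiv), Bu4NCl, DMF, 80 °C
Reagents that add atoms: none
Why: Zerovalent palladium, formed from Pd(OAc)2 and PPh3, inserts into the C4–Br bond of 14, and neither the allylic silyl ether nor the homoallylic amine offers a competing ionisation. The vinylpalladium adds syn across C4a=C5 in a 6-exo-trig closure (ring C4, C3, N2, C1, C7a, C4a); the closest known reaction type is the formate-terminated (reductive) Heck cyclisation of N-(2-haloallyl)amines onto cycloalkenes. The three-atom tether from C7a lets C4 reach C4a only on the face of the C1 arm, so the new stereocentre C4a is set with a cis ring fusion (4aR), and 7-endo attack at C5 would need a strained bridged geometry. Palladium ends on C5 on that same face; H4a is anti to it because the addition is syn, and H6 is anti because the silyloxy group at C6 was placed cis to the C1 arm, so no syn β-hydrogen is available. Formate replaces bromide on palladium and loses CO2, and the hydride so formed reductively eliminates with C5, which becomes the methylene and returns zerovalent palladium. The step needs exo over endo closure and hydride capture over β-elimination or premature reduction of the vinylpalladium; the tether length secures the first, the C6 configuration and the poor leaving-group ability of the silyl ether the second, and the low solubility of HCO2Na in DMF, which keeps the hydride source scarce, the third.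

Step 10
Reactants: 15 (4aR,6S,7S,7aR)-6-{[tert-butyl(dimethyl)silyl]oxy}-2,7-dimethyl-4-methylideneoctahydro-1H-cyclopenta[c]pyridine
Product: 16 (4R,4aS,6S,7S,7aR)-6-{[tert-butyl(dimethyl)silyl]oxy}-2,4,7-trimethyloctahydro-1H-cyclopenta[c]pyridine
Conditions: H2 (1 atm), PtO2 (cat.), EtOH, rt
Reagents that add atoms: none
Why: Heterogeneous hydrogenation of a 1,1-disubstituted alkene; the catalyst should approach the convex face of the cis-fused bicycle (the face of H4a), the concave face being closed by the five-membered ring and its endo silyloxy group, so H4 ends cis to H4a (4R), and platinum is chosen over palladium to limit double-bond migration.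

Step 11
Reactants: 16 (4R,4aS,6S,7S,7aR)-6-{[tert-butyl(dimethyl)silyl]oxy}-2,4,7-trimethyloctahydro-1H-cyclopenta[c]pyridine
Product: 17 (4R,4aS,6S,7S,7aR)-2,4,7-trimethyloctahydro-1H-cyclopenta[c]pyridin-6-ol
Conditions: Bu4NF, THF, rt to 50 °C
Reagents that add atoms: none
Why: Fluoride cleavage of a secondary silyl ether; no other group in 16 responds to fluoride.

Step 12
Reactants: 18 ferulic acid
Product: 19 (E)-3-{3-methoxy-4-[(4-methylbenzenesulfonyl)oxy]phenyl}prop-2-enoic acid
Conditions: TsCl (1.1 equiv), NaOH (2.2 equiv), H2O/THF, 0 °C to rt; then 1 M HCl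
Reagents that add atoms: 4-methylbenzenesulfonyl chloride Cc1ccc(S(=O)(=O)Cl)cc1
Why: Schotten–Baumann sulfonylation of the phenoxide of the dianion; any mixed carboxylic sulfonic anhydride is hydrolysed in the aqueous base, and the acid crystallises on acidification.

Step 13
Reactants: 19 (E)-3-{3-methoxy-4-[(4-methylbenzenesulfonyl)oxy]phenyl}prop-2-enoic acid (two molecules)
Product: 20 (1α,2α,3β,4β)-2,4-bis{3-methoxy-4-[(4-methylbenzenesulfonyl)oxy]phenyl}cyclobutane-1,3-dicarboxylic acid
Conditions: hν (medium-pressure Hg lamp, Pyrex filter), crystalline 19 suspended in hexane, rt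
Reagents that add atoms: none
Why: Topochemical [2+2] photodimerisation of a cinnamic acid crystal; antiparallel neighbours related by a centre of symmetry with their double bonds within about 4 Å give the head-to-tail centrosymmetric dimer, so all four cyclobutane centres are set by the lattice.

Step 14
Reactants: 20 (1α,2α,3β,4β)-2,4-bis{3-methoxy-4-[(4-methylbenzenesulfonyl)oxy]phenyl}cyclobutane-1,3-dicarboxylic acid; 17 (4R,4aS,6S,7S,7aR)-2,4,7-trimethyloctahydro-1H-cyclopenta[c]pyridin-6-ol (2.2 equiv)
Product: 21 bis[(4R,4aS,6R,7S,7aR)-2,4,7-trimethyloctahydro-1H-cyclopenta[c]pyridin-6-yl] (1α,2α,3β,4β)-2,4-bis{3-methoxy-4-[(4-methylbenzenesulfonyl)oxy]phenyl}cyclobutane-1,3-dicarboxylate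
Conditions: PPh3 (3 equiv), diethyl azodicarboxylate (3 equiv), THF, 0 °C to rt
Reagents that add atoms: none
Why: Twofold Mitsunobu esterification; the concave C6 hydroxyl becomes the oxyphosphonium leaving group and each carboxylate attacks from the open convex face with inversion (6S to 6R), while the acid acts only as a nucleophile, so the cyclobutane methines are never acyl-activated, and the aryl tosylates and the tertiary amines do not interfere.

Step 15
Reactants: 21 bis[(4R,4aS,6R,7S,7aR)-2,4,7-trimethyloctahydro-1H-cyclopenta[c]pyridin-6-yl] (1α,2α,3β,4β)-2,4-bis{3-methoxy-4-[(4-methylbenzenesulfonyl)oxy]phenyl}cyclobutane-1,3-dicarboxylate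
Product: 22 bis[(4R,4aS,6R,7S,7aR)-2,4,7-trimethyloctahydro-1H-cyclopenta[c]pyridin-6-yl] (1α,2α,3β,4β)-2,4-bis(4-hydroxy-3-methoxyphenyl)cyclobutane-1,3-dicarboxylate
Conditions: Mg turnings (excess), MeOH, 0 °C to rt; aqueous NH4Cl work-up
Reagents that add atoms: none
Why: Electron-transfer cleavage of the aryl sulfonate S–O bonds by magnesium in methanol frees both phenols; the non-conjugated hindered alkyl esters, the amines and the cyclobutane are not reduced, and no hydroxide or strong alkoxide is needed.

## Compound list

1 | cis-cyclopent-4-ene-1,3-diyl diacetate | CC(=O)O[C@H]1C[C@@H](OC(C)=O)C=C1 | starting material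
2 | nitromethane | C[N+](=O)[O-] | starting material
3 | (1R,4S)-4-(nitromethyl)cyclopent-2-en-1-yl acetate | CC(=O)O[C@H]1C=C[C@@H](C[N+](=O)[O-])C1 | intermediate
4 | (1R,4S)-4-(aminomethyl)cyclopent-2-en-1-yl acetate (not isolated) | CC(=O)O[C@H]1C=C[C@@H](CN)C1 | intermediate
5 | (1R,4S)-4-{[(methoxycarbonyl)amino]methyl}cyclopent-2-en-1-yl acetate | CC(=O)O[C@H]1C=C[C@@H](CNC(=O)OC)C1 | intermediate
6 | (1R,4S)-4-[(methylamino)methyl]cyclopent-2-en-1-ol (not isolated) | O[C@H]1C=C[C@@H](CNC)C1 | intermediate
7 | tert-butyl {[(1S,4R)-4-hydroxycyclopent-2-en-1-yl]methyl}(methyl)carbamate | O[C@H]1C=C[C@@H](CN(C)C(=O)OC(C)(C)C)C1 | intermediate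
8 | tert-butyl methyl{[(1S)-4-oxocyclopent-2-en-1-yl]methyl}carbamate | O=C1C=C[C@@H](CN(C)C(=O)OC(C)(C)C)C1 | intermediate
9 | tert-butyl methyl{[(1R,5S)-5-methyl-4-oxocyclopent-2-en-1-yl]methyl}carbamate | O=C1C=C[C@@H](CN(C)C(=O)OC(C)(C)C)[C@@H]1C | intermediate
10 | tert-butyl {[(1R,4S,5S)-4-hydroxy-5-methylcyclopent-2-en-1-yl]methyl}(methyl)carbamate | O[C@H]1C=C[C@@H](CN(C)C(=O)OC(C)(C)C)[C@@H]1C | intermediate
11 | tert-butyldimethylsilyl {[(1R,4S,5S)-4-{[tert-butyl(dimethyl)silyl]oxy}-5-methylcyclopent-2-en-1-yl]methyl}(methyl)carbamate (not isolated) | CC(C)(C)[Si](C)(C)O[C@H]1C=C[C@@H](CN(C)C(=O)O[Si](C)(C)C(C)(C)C)[C@@H]1C | intermediate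
12 | 1-[(1R,4S,5S)-4-{[tert-butyl(dimethyl)silyl]oxy}-5-methylcyclopent-2-en-1-yl]-N-methylmethanamine | CC(C)(C)[Si](C)(C)O[C@H]1C=C[C@@H](CNC)[C@@H]1C | intermediate
13 | 2,3-dibromoprop-1-ene | BrCC(Br)=C | starting material
14 | N-(2-bromoprop-2-en-1-yl)-1-[(1R,4S,5S)-4-{[tert-butyl(dimethyl)silyl]oxy}-5-methylcyclopent-2-en-1-yl]-N-methylmethanamine | CC(C)(C)[Si](C)(C)O[C@H]1C=C[C@@H](CN(C)CC(Br)=C)[C@@H]1C | intermediate
15 | (4aR,6S,7S,7aR)-6-{[tert-butyl(dimethyl)silyl]oxy}-2,7-dimethyl-4-methylideneoctahydro-1H-cyclopenta[c]pyridine | CC(C)(C)[Si](C)(C)O[C@H]1C[C@@H]2[C@@H](CN(C)CC2=C)[C@@H]1C | intermediate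
16 | (4R,4aS,6S,7S,7aR)-6-{[tert-butyl(dimethyl)silyl]oxy}-2,4,7-trimethyloctahydro-1H-cyclopenta[c]pyridine | CC(C)(C)[Si](C)(C)O[C@H]1C[C@@H]2[C@@H](CN(C)C[C@@H]2C)[C@@H]1C | intermediate
17 | (4R,4aS,6S,7S,7aR)-2,4,7-trimethyloctahydro-1H-cyclopenta[c]pyridin-6-ol | O[C@H]1C[C@@H]2[C@@H](CN(C)C[C@@H]2C)[C@@H]1C | intermediate
18 | ferulic acid | COc1cc(/C=C/C(=O)O)ccc1O | starting material
19 | (E)-3-{3-methoxy-4-[(4-methylbenzenesulfonyl)oxy]phenyl}prop-2-enoic acid | COc1cc(/C=C/C(=O)O)ccc1OS(=O)(=O)c1ccc(C)cc1 | intermediate
20 | (1α,2α,3β,4β)-2,4-bis{3-methoxy-4-[(4-methylbenzenesulfonyl)oxy]phenyl}cyclobutane-1,3-dicarboxylic acid | COc1cc([C@H]2[C@H](C(=O)O)[C@H](c3ccc(OS(=O)(=O)c4ccc(C)cc4)c(OC)c3)[C@H]2C(=O)O)ccc1OS(=O)(=O)c1ccc(C)cc1 | intermediate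
21 | bis[(4R,4aS,6R,7S,7aR)-2,4,7-trimethyloctahydro-1H-cyclopenta[c]pyridin-6-yl] (1α,2α,3β,4β)-2,4-bis{3-methoxy-4-[(4-methylbenzenesulfonyl)oxy]phenyl}cyclobutane-1,3-dicarboxylate | COc1cc([C@H]2[C@H](C(=O)O[C@@H]3C[C@@H]4[C@@H](CN(C)C[C@@H]4C)[C@@H]3C)[C@H](c3ccc(OS(=O)(=O)c4ccc(C)cc4)c(OC)c3)[C@H]2C(=O)O[C@@H]2C[C@@H]3[C@@H](CN(C)C[C@@H]3C)[C@@H]2C)ccc1OS(=O)(=O)c1ccc(C)cc1 | intermediate
22 | bis[(4R,4aS,6R,7S,7aR)-2,4,7-trimethyloctahydro-1H-cyclopenta[c]pyridin-6-yl] (1α,2α,3β,4β)-2,4-bis(4-hydroxy-3-methoxyphenyl)cyclobutane-1,3-dicarboxylate | COc1cc([C@H]2[C@H](C(=O)O[C@@H]3C[C@@H]4[C@@H](CN(C)C[C@@H]4C)[C@@H]3C)[C@H](c3ccc(O)c(OC)c3)[C@H]2C(=O)O[C@@H]2C[C@@H]3[C@@H](CN(C)C[C@@H]3C)[C@@H]2C)ccc1O | target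

## Step count and least certain steps

Total step count: 15. Longest linear sequence: 13 steps (steps 1 to 11, then 14 and 15); the diacid branch (steps 12 and 13) joins at step 14.

**Step 9 (key step).** Three processes could divert it: reduction of the vinylpalladium by formate before it has added to the ring alkene; loss of the silyloxy group by syn β-oxygen elimination from the C5–palladium bond; and rearrangement of the homoallylic C5–palladium species through a cyclopropylcarbinyl intermediate towards the seven-membered isomer. All three come from the organopalladium intermediates. The fallback keeps the same bond and the same compounds but leaves palladium out: 14 is cyclised by a tin hydride chain (Bu3SnH, azobisisobutyronitrile, benzene, 80 °C, slow addition) through a vinyl radical that closes 6-exo onto C4a under the same tether control, and the C5 radical takes hydrogen from tin to give 15 directly. The point to watch there is 1,5-hydrogen transfer from C7a to the vinyl radical. The fallback makes no new compound; it sets out from 14 and returns at 15.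

**Step 6.** Poor facial selectivity in the hydride addition is the likely failure, because the methyl next to the carbonyl and the arm across the ring sit on opposite faces and their influences only partly reinforce each other. If the reduction of 9 gives mainly the epimer tert-butyl {[(1R,4R,5S)-4-hydroxy-5-methylcyclopent-2-en-1-yl]methyl}(methyl)carbamate F1, that alcohol is inverted instead of discarded. Mitsunobu reaction with 4-nitrobenzoic acid (PPh3, diisopropyl azodicarboxylate, THF) gives (1S,4R,5S)-4-{[(tert-butoxycarbonyl)(methyl)amino]methyl}-5-methylcyclopent-2-en-1-yl 4-nitrobenzoate F2, and methanolysis (K2CO3, MeOH) returns to the route at 10. The fallback sets out from 9.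

**Step 13.** The reaction depends entirely on crystal packing: a photostable polymorph, or a lattice with parallel neighbours, would give no dimer or the head-to-head isomer. The fallback changes the crystal, and with it the protecting group and the last step. Setting out from 18, acetylation (Ac2O, pyridine) gives (E)-3-(4-acetoxy-3-methoxyphenyl)prop-2-enoic acid F3. Irradiation of its crystals gives (1α,2α,3β,4β)-2,4-bis(4-acetoxy-3-methoxyphenyl)cyclobutane-1,3-dicarboxylic acid F4. Mitsunobu coupling with 17 as in step 14 gives the bis(O-acetyl) diester bis[(4R,4aS,6R,7S,7aR)-2,4,7-trimethyloctahydro-1H-cyclopenta[c]pyridin-6-yl] (1α,2α,3β,4β)-2,4-bis(4-acetoxy-3-methoxyphenyl)cyclobutane-1,3-dicarboxylate F5. Brief methanolysis of the aryl acetates (K2CO3, MeOH, 0 °C) then returns to the route at 22.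

**Step 1.** Two things could go wrong: the catalyst may select the enantiotopic acetates less well than required (or in the opposite sense), and the product nitronate may react a second time at the remaining allylic acetate. The fallback takes the asymmetry from an enzyme instead of the ligand. Setting out from 1, esterase- or lipase-mediated desymmetrisation gives (1S,4R)-4-hydroxycyclopent-2-en-1-yl acetate F6, which is also an article of commerce. Its one allylic acetate is replaced with retention by nitromethane under an achiral catalyst (Pd(PPh3)4, Cs2CO3, THF) to give (1R,4S)-4-(nitromethyl)cyclopent-2-en-1-ol F7. Acetylation (Ac2O, pyridine) returns to the route at 3.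

**Step 10.** Double-bond migration into the ring on the metal surface, followed by hydrogenation of the isomerised alkene, would erode the C4 configuration, as would incomplete shielding of the concave face. The fallback changes the mechanism from surface syn addition to stepwise hydrogen-atom transfer: 15 is treated with Mn(dpm)3 (dpm = dipivaloylmethanate), PhSiH3 and tert-butyl hydroperoxide in isopropanol. A hydrogen atom adds to the terminal carbon and the tertiary C4 radical then takes its hydrogen from the open convex face, giving 16 without any metal alkyl that could migrate. The fallback makes no new compound; it sets out from 15 and returns at 16.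

**Step 14.** Elimination of the activated C6 oxygen towards C5 or C7, and stalling after the first esterification, are the risks, since the carbinol is secondary, flanked by the C7 methyl, and must react twice on one diacid. The fallback separates inversion from esterification. Setting out from 17, Mitsunobu reaction with the small, acidic 4-nitrobenzoic acid gives (4R,4aS,6R,7S,7aR)-2,4,7-trimethyloctahydro-1H-cyclopenta[c]pyridin-6-yl 4-nitrobenzoate F8. Methanolysis gives the 6R alcohol (4R,4aS,6R,7S,7aR)-2,4,7-trimethyloctahydro-1H-cyclopenta[c]pyridin-6-ol F9. Steglich esterification of F9 with diacid 20 (carbodiimide, 4-dimethylaminopyridine, CH2Cl2), which proceeds with retention, returns to the route at 21.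

## Further compounds

F1 | step 6 | tert-butyl {[(1R,4R,5S)-4-hydroxy-5-methylcyclopent-2-en-1-yl]methyl}(methyl)carbamate | O[C@@H]1C=C[C@@H](CN(C)C(=O)OC(C)(C)C)[C@@H]1C
F2 | step 6 | (1S,4R,5S)-4-{[(tert-butoxycarbonyl)(methyl)amino]methyl}-5-methylcyclopent-2-en-1-yl 4-nitrobenzoate | O=C(O[C@H]1C=C[C@@H](CN(C)C(=O)OC(C)(C)C)[C@@H]1C)c1ccc(cc1)[N+](=O)[O-]
F3 | step 13 | (E)-3-(4-acetoxy-3-methoxyphenyl)prop-2-enoic acid | COc1cc(/C=C/C(=O)O)ccc1OC(C)=O
F4 | step 13 | (1α,2α,3β,4β)-2,4-bis(4-acetoxy-3-methoxyphenyl)cyclobutane-1,3-dicarboxylic acid | COc1cc([C@H]2[C@H](C(=O)O)[C@H](c3ccc(OC(C)=O)c(OC)c3)[C@H]2C(=O)O)ccc1OC(C)=O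
F5 | step 13 | bis[(4R,4aS,6R,7S,7aR)-2,4,7-trimethyloctahydro-1H-cyclopenta[c]pyridin-6-yl] (1α,2α,3β,4β)-2,4-bis(4-acetoxy-3-methoxyphenyl)cyclobutane-1,3-dicarboxylate | COc1cc([C@H]2[C@H](C(=O)O[C@@H]3C[C@@H]4[C@@H](CN(C)C[C@@H]4C)[C@@H]3C)[C@H](c3ccc(OC(C)=O)c(OC)c3)[C@H]2C(=O)O[C@@H]2C[C@@H]3[C@@H](CN(C)C[C@@H]3C)[C@@H]2C)ccc1OC(C)=O
F6 | step 1 | (1S,4R)-4-hydroxycyclopent-2-en-1-yl acetate | O[C@H]1C=C[C@@H](OC(C)=O)C1
F7 | step 1 | (1R,4S)-4-(nitromethyl)cyclopent-2-en-1-ol | O[C@H]1C=C[C@@H](C[N+](=O)[O-])C1
F8 | step 14 | (4R,4aS,6R,7S,7aR)-2,4,7-trimethyloctahydro-1H-cyclopenta[c]pyridin-6-yl 4-nitrobenzoate | O=C(O[C@@H]1C[C@@H]2[C@@H](CN(C)C[C@@H]2C)[C@@H]1C)c1ccc(cc1)[N+](=O)[O-]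
F9 | step 14 | (4R,4aS,6R,7S,7aR)-2,4,7-trimethyloctahydro-1H-cyclopenta[c]pyridin-6-ol | O[C@@H]1C[C@@H]2[C@@H](CN(C)C[C@@H]2C)[C@@H]1C
F0 | step 9 | none | none
F0 | step 10 | none | none
A1 | alternative 1 | O,O'-dibenzyl α-truxillic bis(8-quinolyl)amide | COc1cc([C@H]2[C@H](C(=O)Nc3cccc4cccnc34)[C@H](c3ccc(OCc4ccccc4)c(OC)c3)[C@H]2C(=O)Nc2cccc3cccnc23)ccc1OCc1ccccc1
A2 | alternative 1 | trans-N,N'-di(quinolin-8-yl)cyclobutane-1,3-dicarboxamide | O=C(Nc1cccc2cccnc12)[C@H]1C[C@H](C(=O)Nc2cccc3cccnc23)C1
A3 | alternative 1 | 1-(benzyloxy)-4-iodo-2-methoxybenzene | COc1cc(I)ccc1OCc1ccccc1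
A4 | alternative 2 | endo-acyl exo-methyl norbornene imide (3-methylbicyclo[2.2.1]hept-5-ene-2-carbonyl oxazolidinone) | O=C(N1CCOC1=O)[C@H]1[C@H](C)[C@H]2C=C[C@@H]1C2
A5 | alternative 2 | cyclopenta-1,3-diene | C1=CC=CC1
A6 | alternative 2 | 3-[(E)-but-2-enoyl]oxazolidin-2-one | C/C=C/C(=O)N1CCOC1=O
A7 | alternative 3 | tricyclic cyclopropyl ketone (cyclopropane C4–C4a–C5 fused to the piperidine carbamate and the cyclopentanone) | O=C1[C@@H](C)[C@@H]2CN(C(=O)OC)C[C@@]3(C)[C@@H]2[C@@H]13
A8 | alternative 3 | methyl 3-(4-diazo-3-oxobutan-2-yl)-5-methyl-3,6-dihydro-2H-pyridine-1-carboxylate | [N-]=[N+]=CC(=O)[C@@H](C)[C@H]1C=C(C)CN(C(=O)OC)C1
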